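**Retrosynthetic overview**

1. Target 20 ← ester 19 (fluoride cleavage) ← bis(tosylhydrazone) 16 ← keto-enal 15 ← cycloadduct 13. One reduction removes the C1 carbonyl and moves the ring alkene out to C8=C17.
2. 13 ← acyclic trienone 12 by an intramolecular Diels–Alder reaction. Bonds C5–C10 and C8–C9 form together; the diene is C5=C6–C7=C8, the dienophile C9=C10, and the C1 carbonyl sits in the C1–C4 tether.
3. Enabling feature: rings A and B are cis-fused (H on C5 syn to CH3 on C10) and the C9 chain is syn to CH3-20. This is the print of a carbonyl-endo [4+2] of an (E)-2-methyl enone; ring B is a cyclohexane whose C6–C7 bond can be the new alkene and whose C8 carries the one-carbon branch C17.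
4. 12 ← Michael union at the quaternary C4 of formyl ester 8 with divinyl ketone 5, then Takai and Stille steps for the diene. 5 (C1, C9–C16, C20, the acetate and the C13 centre) comes from (R)-linalool.
5. Ring order: rings A and B close simultaneously in step 10; no ring exists before it.

Key step: step 10

Remarks on the chemistry:
- Read from the SMILES, H-5, CH3-20, the C9 side chain and the C4 carboxyl lie on one face, so the target is the 5-epimer (cis-fused) of the usual labdane skeleton (C4 S, C5 S, C9 S, C10 R, C13 R). Labdane numbering is used throughout; β is the face of CH3-20.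
- Stannane 11 is taken as purchasable.
- In step 7 the pseudoenantiomeric catalysts 9-O-benzylcupreidine and 9-O-benzylcupreine give access to either C4 configuration; the one that gives 2S in a test run is used.

**Route**

Step 1
Reactants: 1 (R)-(−)-linalool
Product: 2 (R)-linalyl acetate
Conditions: Ac2O, DMAP (0.2 equiv), pyridine, 40 °C
Reagents that add atoms: acetic anhydride, CC(=O)OC(C)=O
Why: DMAP-catalysed acylation of the tertiary alcohol, which leaves the C13 centre of the chiral pool untouched.

Step 2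
Reactants: 2 (R)-linalyl acetate
Product: 3 (3R,6E)-3,7-dimethyl-8-oxoocta-1,6-dien-3-yl acetate
Conditions: SeO2 (1.2 equiv), wet 1,4-dioxane, 80 °C
Reagents that add atoms: selenium dioxide, O=[Se]=O
Why: SeO2 allylic oxidation (ene reaction, then [2,3]-sigmatropic shift) attacks the (E)-methyl of the trisubstituted alkene and should run on to the (E)-enal, which fixes the later dienophile geometry (C1 trans to C11, CH3-20 cis to C11).

Step 3
Reactants: 3 (3R,6E)-3,7-dimethyl-8-oxoocta-1,6-dien-3-yl acetate
Product: 4 (3R,6E)-8-hydroxy-3,7-dimethyldeca-1,6,9-trien-3-yl acetate (both C8 epimers)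
Conditions: CH2=CHMgBr (1.05 equiv), THF, −78 °C; aq. NH4Cl
Reagents that add atoms: vinylmagnesium bromide, C=C[Mg]Br
Why: Grignard 1,2-addition to the enal, which at −78 °C should be much faster than attack on the hindered tertiary acetate; the new carbinol centre is oxidised away in step 4.

Step 4
Reactants: 4 (3R,6E)-8-hydroxy-3,7-dimethyldeca-1,6,9-trien-3-yl acetate
Product: 5 (3R,6E)-3,7-dimethyl-8-oxodeca-1,6,9-trien-3-yl acetate
Conditions: Dess–Martin periodinane, pyridine, CH2Cl2, 0 °C; used at once
Reagents that add atoms: none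
Why: Dess–Martin oxidation of the bis-allylic alcohol gives the cross-conjugated divinyl ketone under buffered conditions that spare the acid-sensitive tertiary allylic acetate.

Step 5
Reactants: 6 propanoyl chloride
Product: 7 2-(trimethylsilyl)ethyl propanoate
Conditions: Me3SiCH2CH2OH, pyridine (1.5 equiv), CH2Cl2, 0 °C → rt
Reagents that add atoms: 2-(trimethylsilyl)ethanol, OCC[Si](C)(C)C
Why: acylation of the alcohol by the acid chloride installs an ester that fluoride can later cleave without touching the acetate.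

Step 6
Reactants: 7 2-(trimethylsilyl)ethyl propanoate
Product: 8 2-(trimethylsilyl)ethyl 2-methyl-3-oxopropanoate
Conditions: LiN(iPr)2, THF, −78 °C; HCO2Et, −78 → 0 °C; aq. HCl
Reagents that add atoms: ethyl formate, CCOC=O
Why: crossed Claisen condensation (formylation) of the ester enolate gives the 2-substituted 1,3-dicarbonyl pronucleophile, whose C4 is still stereochemically labile.

Step 7
Reactants: 8 2-(trimethylsilyl)ethyl 2-methyl-3-oxopropanoate; 5 (3R,6E)-3,7-dimethyl-8-oxodeca-1,6,9-trien-3-yl acetate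
Product: 9 2-(trimethylsilyl)ethyl (2S,6E,10R)-10-acetoxy-2-formyl-2,6,10-trimethyl-5-oxododeca-6,11-dienoate
Conditions: 9-O-benzylcupreidine (10 mol %), CH2Cl2, −20 °C
Reagents that add atoms: none
Why: organocatalytic Michael addition of a 2-substituted 1,3-dicarbonyl compound to a vinyl ketone, in which the quinuclidine nitrogen deprotonates the enol of 8 and the 6′-OH binds the enone, so that one face of the ion pair adds to the unsubstituted vinyl terminus and sets C4 as the (S) quaternary centre; the trisubstituted enone terminus is too hindered to compete.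

Step 8
Reactants: 9 2-(trimethylsilyl)ethyl (2S,6E,10R)-10-acetoxy-2-formyl-2,6,10-trimethyl-5-oxododeca-6,11-dienoate
Product: 10 2-(trimethylsilyl)ethyl (2S,6E,10R)-10-acetoxy-2-[(E)-2-iodoethenyl]-2,6,10-trimethyl-5-oxododeca-6,11-dienoate
Conditions: CrCl2 (6 equiv), CHI3 (2 equiv), THF–1,4-dioxane, 0 °C → rt
Reagents that add atoms: iodoform, IC(I)I
Why: Takai olefination, in which the geminal dichromium reagent adds to the aldehyde only (ketone and esters are spared) and should give the (E)-vinyl iodide at C5=C6.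

Step 9
Reactants: 10 2-(trimethylsilyl)ethyl (2S,6E,10R)-10-acetoxy-2-[(E)-2-iodoethenyl]-2,6,10-trimethyl-5-oxododeca-6,11-dienoate; 11 (E)-3-(tributylstannyl)prop-2-en-1-ol
Product: 12 2-(trimethylsilyl)ethyl (2S,6E,10R)-10-acetoxy-2-[(1E,3E)-5-hydroxypenta-1,3-dien-1-yl]-2,6,10-trimethyl-5-oxododeca-6,11-dienoate
Conditions: CuTC (copper thiophene-2-carboxylate, monovalent copper, 1.5 equiv), NMP, 0 °C → rt
Reagents that add atoms: none
Why: copper-mediated Stille-type coupling with retention of both alkene geometries gives the (1E,3E)-diene, and because no zerovalent palladium is present the tertiary allylic acetate cannot ionise.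

Step 10
Reactants: 12 2-(trimethylsilyl)ethyl (2S,6E,10R)-10-acetoxy-2-[(1E,3E)-5-hydroxypenta-1,3-dien-1-yl]-2,6,10-trimethyl-5-oxododeca-6,11-dienoate
Product: 13 2-(trimethylsilyl)ethyl (13R)-13-acetoxy-17-hydroxy-1-oxo-5β-labda-6,14-dien-19-oate (cis-fused; H-5 β, H-8 β, H-9 α, CH3-20 β, C4 ester β)
Conditions: PhMe (0.01 M, degassed), BHT (cat.), 110 °C, sealed tube
Reagents that add atoms: none
Why: Thermal, concerted but asynchronous [4+2] cycloaddition (intramolecular Diels–Alder reaction, type 1) of the (1E,3E)-diene C5=C6–C7=C8 with the enone C9=C10, which is activated by the C1 carbonyl inside the tether. The closest known reaction type is the cyclisation of 1,7,9-decatrien-3-ones to cis-fused octalones through the carbonyl-endo transition state. Ring B closes as the six-membered cycloadduct ring through both new bonds (C5–C10 and C8–C9, new C6=C7 alkene), and ring A closes in the same event as the six-membered ring of the C1–C4 tether through C5–C10, in a chair-like fused mode. C9 and C10 follow from the (E)-enone (suprafacial addition keeps C11 and CH3-20 cis), C5 from the endo position of the C1 carbonyl (H-5 syn to CH3-20, cis fusion) and C8 from the (E)-C7=C8 alkene (erased in step 11); the absolute sense of all of them is relayed from C4, because in the chair tether the flat ester should take the axial site that faces the incoming CH3-20 and the C18 methyl the equatorial one, a methyl/methyl syn-diaxial contact being the costlier alternative. The step needs endo over exo selectivity and one diene face: the first should be secured because the endo mode places the carbonyl under the diene and both alkyl groups of the trisubstituted dienophile (CH3-20 and C11) outside, the second by the quaternary C4 centre next to the diene. Only the conjugated C9=C10 bond is activated, so the isolated C14=C15 vinyl group should stay out.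

Step 11
Reactants: 13 2-(trimethylsilyl)ethyl (13R)-13-acetoxy-17-hydroxy-1-oxo-5β-labda-6,14-dien-19-oate
Product: 15 2-(trimethylsilyl)ethyl (13R)-13-acetoxy-1,17-dioxo-5β-labda-7,14-dien-19-oate, via β,γ-unsaturated aldehyde 14 (not isolated)
Conditions: Dess–Martin periodinane, pyridine, CH2Cl2, 0 °C; then DBU (0.2 equiv), 0 °C
Reagents that add atoms: none
Why: Dess–Martin oxidation of the primary alcohol, then base-mediated conjugation through the dienolate (protonation at C6), which moves the ring alkene from C6=C7 to C7=C8 and erases C8 while no other stereocentre is acidic.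

Step 12
Reactants: 15 2-(trimethylsilyl)ethyl (13R)-13-acetoxy-1,17-dioxo-5β-labda-7,14-dien-19-oate
Product: 16 1,17-bis(tosylhydrazone) of 15
Conditions: TsNHNH2 (3 equiv), PPTS (cat.), EtOH–THF, 50 °C
Reagents that add atoms: p-toluenesulfonyl hydrazide, Cc1ccc(cc1)S(=O)(=O)NN
Why: hydrazone condensation at both carbonyls, the enal reacting first and the hindered C1 ketone on warming, under acid mild enough for the tertiary acetate.

Step 13
Reactants: 16 1,17-bis(tosylhydrazone) of 15
Product: 19 2-(trimethylsilyl)ethyl (13R)-13-acetoxy-5β-labda-8(17),14-dien-19-oate, via bis(borylhydrazine) 17 (not isolated), via bis-diazene 18 (not isolated)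
Conditions: catecholborane (4 equiv), CHCl3, 0 °C → rt; then NaOAc·3H2O, reflux
Reagents that add atoms: none
Why: tosylhydrazone reduction with catecholborane, in which hydride adds to each C=N and acetate-induced loss of sulfinate gives the diazenes; the C1 diazene loses N2 to leave CH2, and the allylic one passes its hydrogen to C7 in a retro-ene step that places the alkene at the exocyclic C8=C17 position (reductive 1,3-transposition), with no stereocentre formed.

Step 14
Reactants: 19 2-(trimethylsilyl)ethyl (13R)-13-acetoxy-5β-labda-8(17),14-dien-19-oate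
Product: 20 (13R)-13-acetoxy-5β-labda-8(17),14-dien-19-oic acid (CNP0230281.1)
Conditions: Bu4NF, THF, 0 °C → rt; aq. NH4Cl
Reagents that add atoms: none
Why: fluoride-induced β-elimination of the 2-(trimethylsilyl)ethyl ester starts at silicon, so it is not slowed by the hindered C19 carboxyl and should leave the tertiary acetate in place.

**Compound list**

1 | (R)-(−)-linalool, (3R)-3,7-dimethylocta-1,6-dien-3-ol | C=C[C@@](C)(CCC=C(C)C)O | starting material
2 | (R)-linalyl acetate, (3R)-3,7-dimethylocta-1,6-dien-3-yl acetate | C=C[C@@](C)(CCC=C(C)C)OC(C)=O | intermediate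
3 | (3R,6E)-3,7-dimethyl-8-oxoocta-1,6-dien-3-yl acetate | C=C[C@@](C)(CC/C=C(\C)C=O)OC(C)=O | intermediate
4 | (3R,6E)-8-hydroxy-3,7-dimethyldeca-1,6,9-trien-3-yl acetate, both C8 epimers | C=C[C@@](C)(CC/C=C(\C)C(O)C=C)OC(C)=O | intermediate
5 | (3R,6E)-3,7-dimethyl-8-oxodeca-1,6,9-trien-3-yl acetate | C=C[C@@](C)(CC/C=C(\C)C(=O)C=C)OC(C)=O | intermediate
6 | propanoyl chloride | CCC(Cl)=O | starting material
7 | 2-(trimethylsilyl)ethyl propanoate | CCC(=O)OCC[Si](C)(C)C | intermediate
8 | 2-(trimethylsilyl)ethyl 2-methyl-3-oxopropanoate (racemic, enol and aldehyde forms) | CC(C=O)C(=O)OCC[Si](C)(C)C | intermediate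
9 | 2-(trimethylsilyl)ethyl (2S,6E,10R)-10-acetoxy-2-formyl-2,6,10-trimethyl-5-oxododeca-6,11-dienoate | C[Si](C)(C)CCOC(=O)[C@](C)(C=O)CCC(=O)/C(C)=C/CC[C@@](C)(OC(C)=O)C=C | intermediate
10 | 2-(trimethylsilyl)ethyl (2S,6E,10R)-10-acetoxy-2-[(E)-2-iodoethenyl]-2,6,10-trimethyl-5-oxododeca-6,11-dienoate | C[Si](C)(C)CCOC(=O)[C@](C)(/C=C/I)CCC(=O)/C(C)=C/CC[C@@](C)(OC(C)=O)C=C | intermediate
11 | (E)-3-(tributylstannyl)prop-2-en-1-ol | CCCC[Sn](CCCC)(CCCC)/C=C/CO | starting material
12 | 2-(trimethylsilyl)ethyl (2S,6E,10R)-10-acetoxy-2-[(1E,3E)-5-hydroxypenta-1,3-dien-1-yl]-2,6,10-trimethyl-5-oxododeca-6,11-dienoate | C[Si](C)(C)CCOC(=O)[C@](C)(/C=C/C=C/CO)CCC(=O)/C(C)=C/CC[C@@](C)(OC(C)=O)C=C | intermediate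
13 | 2-(trimethylsilyl)ethyl (13R)-13-acetoxy-17-hydroxy-1-oxo-5β-labda-6,14-dien-19-oate (cis-fused; H-5 β, H-8 β, H-9 α, CH3-20 β, C4 ester β) | C=C[C@@](C)(CC[C@H]1[C@H](CO)C=C[C@H]2[C@]1(C)C(=O)CC[C@]2(C)C(=O)OCC[Si](C)(C)C)OC(C)=O | intermediate
14 | 2-(trimethylsilyl)ethyl (13R)-13-acetoxy-1,17-dioxo-5β-labda-6,14-dien-19-oate (H-8 β) | C=C[C@@](C)(CC[C@H]1[C@H](C=O)C=C[C@H]2[C@]1(C)C(=O)CC[C@]2(C)C(=O)OCC[Si](C)(C)C)OC(C)=O | intermediate (not isolated)
15 | 2-(trimethylsilyl)ethyl (13R)-13-acetoxy-1,17-dioxo-5β-labda-7,14-dien-19-oate | C=C[C@@](C)(CC[C@H]1C(C=O)=CC[C@H]2[C@]1(C)C(=O)CC[C@]2(C)C(=O)OCC[Si](C)(C)C)OC(C)=O | intermediate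
16 | 1,17-bis(tosylhydrazone) of 15 (hydrazone geometry not defined) | C=C[C@@](C)(CC[C@H]1C(C=NNS(=O)(=O)c3ccc(C)cc3)=CC[C@H]2[C@]1(C)C(=NNS(=O)(=O)c3ccc(C)cc3)CC[C@]2(C)C(=O)OCC[Si](C)(C)C)OC(C)=O | intermediate
17 | 1,17-bis[N-(1,3,2-benzodioxaborol-2-yl)-N′-tosylhydrazino] compound from 16 (C1 configuration not defined) | C=C[C@@](C)(CC[C@H]1C(CN(B3Oc4ccccc4O3)NS(=O)(=O)c3ccc(C)cc3)=CC[C@H]2[C@]1(C)C(N(B3Oc4ccccc4O3)NS(=O)(=O)c3ccc(C)cc3)CC[C@]2(C)C(=O)OCC[Si](C)(C)C)OC(C)=O | intermediate (not isolated)
18 | 1,17-bis(diazenyl) compound, allylic diazene at C17 with C7=C8 (C1 configuration not defined) | C=C[C@@](C)(CC[C@H]1C(CN=N)=CC[C@H]2[C@]1(C)C(N=N)CC[C@]2(C)C(=O)OCC[Si](C)(C)C)OC(C)=O | intermediate (not isolated)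
19 | 2-(trimethylsilyl)ethyl (13R)-13-acetoxy-5β-labda-8(17),14-dien-19-oate | C=C[C@@](C)(CC[C@H]1C(=C)CC[C@H]2[C@]1(C)CCC[C@]2(C)C(=O)OCC[Si](C)(C)C)OC(C)=O | intermediate
20 | (13R)-13-acetoxy-5β-labda-8(17),14-dien-19-oic acid, CNP0230281.1 (C4 S, C5 S, C9 S, C10 R, C13 R) | C=C[C@@](C)(CC[C@H]1C(=C)CC[C@H]2[C@]1(C)CCC[C@]2(C)C(=O)O)OC(C)=O | target

**Step count and risks**

Total step count: 14. Longest linear sequence: 12 steps (steps 1–4, then 7–14, from 1).

Steps most likely to fail:

Step 10. What may go wrong: the C4 centre may discriminate poorly between the two diene faces (the ester-axial and methyl-axial chair tethers differ by little), some material may leak through the carbonyl-exo, trans-fused mode, and long heating may ionise the tertiary allylic acetate. The fallback replaces substrate control at 110 °C by reagent control at low temperature and sets out from 12. The primary alcohol is silylated (TBSCl, imidazole, DMF) to 2-(trimethylsilyl)ethyl (2S,6E,10R)-10-acetoxy-2-[(1E,3E)-5-(tert-butyldimethylsilyloxy)penta-1,3-dien-1-yl]-2,6,10-trimethyl-5-oxododeca-6,11-dienoate F3. This is cyclised at −78 °C in CH2Cl2 with a proline-derived B-(o-tolyl)oxazaborolidine activated by Tf2NH (20 mol %), whose enantiomer is chosen to match the wanted diene face; the boron-bound C1 carbonyl should enforce the endo mode. The product is the 17-O-TBS ether of 13, F4, from which HF·pyridine in THF–pyridine at 0 °C removes the silyl group, coming back to the route at 13.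

Step 7. What may go wrong: the catalyst may differentiate the enol faces of the small formyl ester poorly (low diastereomeric excess), and the amine may trigger retro-Claisen loss of the formyl group. The fallback uses a stoichiometric chiral amine and sets out from 8. Condensation with 1-phenylethylamine (whichever enantiomer leads to the 2S centre of 9; PhMe, molecular sieves) gives the hydrogen-bonded enamino ester 2-(trimethylsilyl)ethyl (Z)-2-methyl-3-[(1-phenylethyl)amino]prop-2-enoate F1. F1 adds to 5 in THF at rt in an aza-ene-type Michael reaction under neutral conditions to give the imine 2-(trimethylsilyl)ethyl (2S,6E,10R)-10-acetoxy-2,6,10-trimethyl-5-oxo-2-{[(1-phenylethyl)imino]methyl}dodeca-6,11-dienoate F2. Hydrolysis with aqueous acetic acid comes back to the route at 9.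

Step 13. What may go wrong: hydrazone formation or hydride addition at the hindered C1 position next to the quaternary C10 may stay incomplete, so that C1 remains oxygenated while the enal part reacts normally. The fallback separates the two tasks and sets out from 15. With 1.05 equiv TsNHNH2 at rt only the aldehyde condenses, giving the 17-mono(tosylhydrazone) of 15, F5. Catecholborane, then NaOAc·3H2O, transposes it to 2-(trimethylsilyl)ethyl (13R)-13-acetoxy-1-oxo-5β-labda-8(17),14-dien-19-oate F6. NaBH4 (MeOH, 0 °C) gives the C1 alcohol 2-(trimethylsilyl)ethyl (13R)-13-acetoxy-1-hydroxy-5β-labda-8(17),14-dien-19-oate F7. 1,1′-Thiocarbonyldiimidazole (DMAP, PhMe, 80 °C) gives the 1-O-(imidazol-1-ylthiocarbonyl) derivative of F7, F8. Bu3SnH and AIBN (PhMe, 90 °C, Barton–McCombie deoxygenation) then come back to the route at 19.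

Further compounds
F1 | step 7 | 2-(trimethylsilyl)ethyl (Z)-2-methyl-3-[(1-phenylethyl)amino]prop-2-enoate (one enantiomer; 1-phenylethyl group drawn without its configuration here and in F2) | CC(N/C=C(/C)C(=O)OCC[Si](C)(C)C)c1ccccc1
F2 | step 7 | 2-(trimethylsilyl)ethyl (2S,6E,10R)-10-acetoxy-2,6,10-trimethyl-5-oxo-2-{[(1-phenylethyl)imino]methyl}dodeca-6,11-dienoate | CC(N=C[C@](C)(CCC(=O)/C(C)=C/CC[C@@](C)(OC(C)=O)C=C)C(=O)OCC[Si](C)(C)C)c1ccccc1
F3 | step 10 | 2-(trimethylsilyl)ethyl (2S,6E,10R)-10-acetoxy-2-[(1E,3E)-5-(tert-butyldimethylsilyloxy)penta-1,3-dien-1-yl]-2,6,10-trimethyl-5-oxododeca-6,11-dienoate | C[Si](C)(C)CCOC(=O)[C@](C)(/C=C/C=C/CO[Si](C)(C)C(C)(C)C)CCC(=O)/C(C)=C/CC[C@@](C)(OC(C)=O)C=C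
F4 | step 10 | 2-(trimethylsilyl)ethyl (13R)-13-acetoxy-17-(tert-butyldimethylsilyloxy)-1-oxo-5β-labda-6,14-dien-19-oate | C=C[C@@](C)(CC[C@H]1[C@H](CO[Si](C)(C)C(C)(C)C)C=C[C@H]2[C@]1(C)C(=O)CC[C@]2(C)C(=O)OCC[Si](C)(C)C)OC(C)=O
F5 | step 13 | 17-mono(tosylhydrazone) of 15 | C=C[C@@](C)(CC[C@H]1C(C=NNS(=O)(=O)c3ccc(C)cc3)=CC[C@H]2[C@]1(C)C(=O)CC[C@]2(C)C(=O)OCC[Si](C)(C)C)OC(C)=O
F6 | step 13 | 2-(trimethylsilyl)ethyl (13R)-13-acetoxy-1-oxo-5β-labda-8(17),14-dien-19-oate | C=C[C@@](C)(CC[C@H]1C(=C)CC[C@H]2[C@]1(C)C(=O)CC[C@]2(C)C(=O)OCC[Si](C)(C)C)OC(C)=O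
F7 | step 13 | 2-(trimethylsilyl)ethyl (13R)-13-acetoxy-1-hydroxy-5β-labda-8(17),14-dien-19-oate (C1 configuration not defined) | C=C[C@@](C)(CC[C@H]1C(=C)CC[C@H]2[C@]1(C)C(O)CC[C@]2(C)C(=O)OCC[Si](C)(C)C)OC(C)=O
F8 | step 13 | 2-(trimethylsilyl)ethyl (13R)-13-acetoxy-1-(imidazol-1-ylthiocarbonyloxy)-5β-labda-8(17),14-dien-19-oate | C=C[C@@](C)(CC[C@H]1C(=C)CC[C@H]2[C@]1(C)C(OC(=S)n3ccnc3)CC[C@]2(C)C(=O)OCC[Si](C)(C)C)OC(C)=O
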